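## The problem

Atom numbers follow the geranylgeraniol skeleton. They are C1 (CH2OH), C2=C3 (Z, methyl C20 on C3), C4, C5, C6=C7, C19 (CH2OAc on C7), C8 (carbinol carbon), C9, C10=C11, C18 (lactone C=O on C11), C12, C13 and C14=C15 (methyls C16, C17).

- **Chain and ring.** The target is an open C20 chain with one ring, the 5,6-dihydro-2H-pyran-2-one O–C18(=O)–C11=C10–C9–C8. The task is therefore chain assembly with four trisubstituted alkenes, three of them stereodefined: 2Z, 6E and the ring-locked C10=C11.
- **Stereocentre.** C8 (R) is the only stereocentre. Nothing in the molecule can control it, so a catalyst has to set it. As an allylic acyloxy carbon it can be lost again by ionisation (acid, Pd(0)) or by a [3,3] shift.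
- **Hardest atom.** C7 is an sp2 carbon whose three carbon arms are all different and all functionalised. They are C6H= leading into the chain, C19H2OAc cis to C5, and C8 trans to C5.
- **Oxygen differentiation.** Two primary allylic oxygens must end up different (C1–OH free, C19–OAc) beside a third ester. No hydride, organometallic or hydroxide step is possible once the acetate or the lactone is in place.
- **Sensitive groups.** The 2Z allylic alcohol is acid-labile (ionisation, Z/E loss, cyclisation). 2-(Acetoxymethyl)enals are Morita–Baylis–Hillman-type electrophiles that do not tolerate nucleophilic amines or phosphines.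
- **Feature that makes the key step possible.** It is the pattern at C7 itself. C6 is an olefinic CH that can come from an aldehyde. C19, cis to the chain, is a one-carbon unit that can come from an electrophile. C8, trans to the chain, can be carried at the aldehyde level as a 1,3-dioxolane. A β-oxido phosphonium ylide delivers exactly this substitution and geometry when C7 is the ylide carbon.

## Retrosynthesis

**27 ⇒ 26 (O–Si at C1).** No skeletal bond is cut. The C1 oxygen is the oxygen of nerol itself and stays masked from the first step, whereas the C19 oxygen enters already acetylated. The two primary allylic oxygens therefore never have to be told apart chemically. The forward step must remove silicon without base (acetate migration, lactone opening) and without strong acid.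

**26 ⇒ 25 (C10=C11).** The ring is opened at its alkene rather than at C18–O. A lactonisation would need a Z-selective olefination of a β-acyloxy aldehyde that eliminates easily, whereas ring closure at C10=C11 gives the cis arrangement of C9 and C18 automatically. The forward metathesis must engage the one vinyl group and the one 1,1-disubstituted acrylate and leave three trisubstituted alkenes alone.

**25 ⇒ 16 + 23 (C18–O bond).** An ester bond divides the molecule into the left part 16 and the acid 23, which carries C11–C18. Both are acyclic and 23 is achiral. The acylation must be neutral, so that the C8 hydroxyl is never an alkoxide next to the C19 acetate.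

**16 ⇒ 13 + 14 (C8–C9).** This cut creates C8 by a catalytic enantioselective allylation of the enal 13 with 14. The neighbouring cut C7–C8 would need a stereodefined C7 alkenyl metal and a β,γ-unsaturated aldehyde that isomerises. Here the aldehyde is a stable E-enal and the nucleophile is commercial. The precursor 13 has no stereocentre.

**13 ⇒ 12 ⇒ 5 + 6 + 7 (C6=C7 and C7–C19, key step).**

- The enal 13 is the unmasked acetal 12. In 12 two bonds at C7 are cut at once, so that C7–C8 comes from the salt 6, C6 from the aldehyde 5 and C19, with its acetate, from 7.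
- A cut of C6=C7 alone leaves the C19 oxygen and the oxidation level of C8 to be adjusted later. The double cut delivers the geometry, the acetate and the aldehyde level of C8 together.
- Two of the three precursors are commercial and the third is a C7 aldehyde.
- The forward reaction must place C19 cis to C5.

**5 ⇒ 3 ⇒ 2 ⇒ 1 (isopropylidene terminus of nerol).** Nerol 1 already holds C1–C6, C20 and the 2Z alkene. Only its terminal C3 unit is cut off. Building the Z alkene anew would cost more steps and selectivity. The forward sequence must oxidise the remote alkene only.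

**23 ⇒ 21 ⇒ 20 ⇒ 17 + 18 (C11–C12 and the sacrificial methylene).** Alkylation of 17 with 18 forms C11–C12, and a Horner–Wadsworth–Emmons methylenation then gives the acrylate 21. All the reactions are standard and run in parallel with the main line.

## Roads not taken

**Alternative 1:** (the most obvious)

- **Cut and key step.** Only C6=C7 is cut, by a Horner–Wadsworth–Emmons reaction of 5 with the phosphonate A1 to give the enoate A2. Reduction and re-oxidation give the enal A3, which enters the same endgame. The C19 silyl ether is removed and acetylated at the end.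
- **Why the chosen plan is better.**
  - C8 arrives at the ester level, so two redox steps are needed. These exclude an acetate, which forces a third protecting group and a late choice between two primary allylic silyl ethers.
  - The anion of A1 has a β-silyloxy leaving group.
  - α-Branched phosphonoacetates give only moderate geometry control with aliphatic aldehydes.
  - The road costs at least four more steps and solves the differentiation problem by protecting groups, not by design.

**Alternative 2:**

- **Cut and key step.** C6=C7 is treated as a former alkyne and C7–C8 and C7–C19 are cut. Aldehyde 5 is homologated to the alkyne A4. A4 is added enantioselectively to a four-carbon β,γ-unsaturated aldehyde to give the propargylic alcohol A5. Hydroxyl-directed ruthenium-catalysed trans-hydrostannation gives the stannane A6 (Sn on C7, cis to C5), and tin is then exchanged for CH2OH.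
- **Why the chosen plan is better.**
  - The geometry control is good, but the aldehyde partner isomerises readily.
  - The exchange of tin for the hydroxymethyl group takes two to three steps.
  - The resulting 1,3-diol still has to be mono-acetylated.
  - The main line becomes five to six steps longer and uses stoichiometric tin twice.

**Alternative 3:**

- **Cut and key step.** The C6–C7 bond is cut at the alcohol level. Nozaki–Hiyama–Kishi coupling of 5 with the finished bromovinyl lactone A7 gives the allylic alcohol A8 (C6–OH, C7=C19H2). Its oxygen function must then travel from C6 to C19 as acetate.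
- **Why the chosen plan is better.** The convergence is attractive, but the 1,3-transposition has no reliable mechanism here.
  - The Pd(II)-catalysed [3,3] shift of allylic acetates passes through a C–Pd bond at the central carbon, which is fully substituted (C7).
  - Pd(0) would also ionise the allylic C8–O lactone bond and endanger the stereocentre.
  - Oxo-rhenium or acid catalysis threatens the 2Z allylic terminus.
  - The geometry would rest on thermodynamics alone.

Key step: step 4

Remark: 3, 4, 9, 10, 11 and 20 are racemates or diastereomer mixtures whose stereocentres are erased later. For 11 the SMILES shows the relative configuration of the productive diastereomer (one enantiomer drawn).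

## Steps

Step 1
Reactants: 1 nerol
Product: 2 tert-butyl{[(2Z)-3,7-dimethylocta-2,6-dien-1-yl]oxy}diphenylsilane
Conditions: TBDPSCl, imidazole, CH2Cl2, 0 °C → rt
Reagents that add atoms: tert-butyl(chloro)diphenylsilane, CC(C)(C)[Si](Cl)(c1ccccc1)c1ccccc1
Why: Standard silylation of a primary alcohol. TBDPS is chosen because it withstands aryllithium at low temperature, aqueous acid and Ti(IV), and leaves with buffered fluoride at the end.

Step 2
Reactants: 2 neryl silyl ether
Product: 3 tert-butyl{[(2Z)-5-(3,3-dimethyloxiran-2-yl)-3-methylpent-2-en-1-yl]oxy}diphenylsilane (racemic)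
Conditions: mCPBA (1 equiv), CH2Cl2, −20 °C
Reagents that add atoms: 3-chloroperoxybenzoic acid, OOC(=O)c1cccc(Cl)c1
Why: Prilezhaev epoxidation. The remote isopropylidene alkene is more electron-rich than C2=C3, which is deactivated inductively by the allylic oxygen and shielded by the bulky silyl group. The new stereocentre is irrelevant because it is cleaved in step 3.

Step 3
Reactants: 3 epoxide
Product: 5 (4Z)-6-[(tert-butyldiphenylsilyl)oxy]-4-methylhex-4-enal, via diol 4 (not isolated)
Conditions: H5IO6, THF/H2O, 0 °C
Reagents that add atoms: none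
Why: Acid-assisted opening of the epoxide at its tertiary carbon gives the diol, which periodate cleaves (Malaprade reaction) in the same flask. This is the usual way to degrade geranyl and neryl termini to the C7 aldehyde. The Z alkene and the silyl ether are inert.

Step 4
Reactants: 5 aldehyde; 6 (1,3-dioxolan-2-ylmethyl)triphenylphosphonium bromide; 7 bromomethyl acetate
Product: 12 (2E,6Z)-8-[(tert-butyldiphenylsilyl)oxy]-2-(1,3-dioxolan-2-yl)-6-methylocta-2,6-dien-1-yl acetate, via ylide 8 (not isolated), via lithium betaine 9 (not isolated), via β-oxido ylide 10 (not isolated), via alkylated betaine 11 (not isolated)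
Conditions: 6, PhLi (1 equiv), LiBr, THF/Et2O, −78 → 0 °C; 5, −78 °C; PhLi (1 equiv), −78 → −30 °C; 7, −78 °C → rt
Reagents that add atoms: none
Why: Proposed new method: the closest known reaction type is the Wittig–Schlosser (SCOOPY) three-component olefination, in which β-lithiooxy phosphonium ylides made from unstabilised alkylidene ylides and aldehydes are trapped by formaldehyde or halomethyl esters to give trisubstituted allylic alcohols or esters with the new CH2O arm cis to the aldehyde residue; the new element is the acetal-bearing ylide 8. Ylide 8 adds to 5 at −78 °C, and lithium bromide holds the adduct as the open betaine 9 (both diastereomers), which cannot lose phosphine oxide at this temperature. The second equivalent of base removes the proton on C7, C7 becomes planar in 10, and the erythro/threo mixture converges on one species. Ylide 10 is alkylated at C7 by the highly SN2-active α-acyloxy bromide 7, which gives 11. Syn loss of triphenylphosphine oxide on warming then places C19 cis and C8 trans to C5, the same sense as protonation in the Schlosser E-olefination. No ring is closed and no stereocentre survives, so the only stereochemical element created is the C6=C7 geometry, and the branched dioxolanyl group, as the larger C7 substituent, reinforces the usual preference. The step needs C- over O-alkylation (the ylide carbon is by far the more nucleophilic site) and attack at CH2Br rather than at the acetate carbonyl (favoured at −78 °C by the oxygen-accelerated SN2). It also needs no β-elimination of acetal oxygen from 8 or 10: opening of the dioxolane leaves the alkoxide tethered and is reversible, and 8 is routinely handled with strong base.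

Step 5
Reactants: 12 acetal
Product: 13 (2E,6Z)-8-[(tert-butyldiphenylsilyl)oxy]-2-formyl-6-methylocta-2,6-dien-1-yl acetate
Conditions: 1 M aq HCl, THF, 0 °C → rt
Reagents that add atoms: water, O
Why: Hydrolysis of an α,β-unsaturated acetal through an allyl-stabilised oxocarbenium ion is fast under mild acid, which TBDPS, the acetate and the 2Z allylic ether withstand. The E-enal (C5 trans to CHO) is also the thermodynamic isomer, so the geometry cannot drift the wrong way.

Step 6
Reactants: 13 enal; 14 allyltributylstannane
Product: 16 (2E,6Z)-8-[(tert-butyldiphenylsilyl)oxy]-2-[(1R)-1-hydroxybut-3-en-1-yl]-6-methylocta-2,6-dien-1-yl acetate, via stannyl ether 15 (not isolated)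
Conditions: (R)-BINOL (20 mol %), Ti(OiPr)4 (10 mol %), 4 Å MS, CH2Cl2, −20 °C; aq NaHCO3
Reagents that add atoms: none
Why: Keck allylation, well precedented on α-substituted E-enals. The (R)-BINOL–Ti(IV) complex directs the stannane to the Re face, which gives the (R)-carbinol when the aldehyde residue outranks allyl. The conditions are neutral and free of nucleophilic amines, so the acetoxymethyl enal is attacked only at C=O.

Step 7
Reactants: 17 triethyl phosphonoacetate; 18 5-bromo-2-methylpent-2-ene
Product: 20 ethyl 2-(diethoxyphosphoryl)-6-methylhept-5-enoate (racemic), via sodium phosphonoenolate 19 (not isolated)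
Conditions: NaH, DMF, 0 °C; 18, 60 °C
Reagents that add atoms: none
Why: SN2 alkylation of a stabilised phosphonate carbanion with a primary homoallylic bromide forms C11–C12. A slight excess of 17 should suppress dialkylation.

Step 8
Reactants: 20 phosphonate
Product: 21 ethyl 6-methyl-2-methylidenehept-5-enoate
Conditions: 37 % aq CH2O, K2CO3, H2O/THF, rt → 60 °C
Reagents that add atoms: formaldehyde, C=O
Why: Horner–Wadsworth–Emmons methylenation of an α-alkyl phosphonoacetate under aqueous carbonate is the standard entry to 2-alkylacrylates. No geometry issue arises.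

Step 9
Reactants: 21 acrylate ester
Product: 23 6-methyl-2-methylidenehept-5-enoic acid, via lithium carboxylate 22 (not isolated)
Conditions: LiOH, THF/MeOH/H2O, rt; 1 M HCl
Reagents that add atoms: lithium hydroxide, [Li+].[OH-]
Why: Plain saponification. The α-alkyl group slows conjugate addition of hydroxide to the acrylate.

Step 10
Reactants: 16 alcohol; 23 acid
Product: 25 (1R)-configured 6-methyl-2-methylidenehept-5-enoate ester of 16 at O8, via O-acylisourea 24 (not isolated)
Conditions: DCC, DMAP (cat.), CH2Cl2, 0 °C → rt
Reagents that add atoms: none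
Why: Steglich esterification. The C8–O bond is not touched, so the configuration is retained. The neutral medium keeps the C8 hydroxyl un-ionised, so 1,3-migration of the C19 acetyl group is not triggered.

Step 11
Reactants: 25 diene ester
Product: 26 (2E,6Z)-8-[(tert-butyldiphenylsilyl)oxy]-6-methyl-2-[(2R)-5-(4-methylpent-3-en-1-yl)-6-oxo-3,6-dihydro-2H-pyran-2-yl]octa-2,6-dien-1-yl acetate
Conditions: Grubbs II (5–10 mol %), CH2Cl2 (2 mM), reflux
Reagents that add atoms: none
Why: Ring-closing metathesis of homoallyl 2-alkylacrylates to 3-alkyl-5,6-dihydropyran-2-ones is well precedented. Ruthenium loads at the only monosubstituted alkene and closes the six-membered ring on the 1,1-disubstituted acrylate. Closure on C6=C7, C2=C3 or C14=C15 would give four-, eight- or nine-membered rings.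

Step 12
Reactants: 26 silyl ether
Product: 27 target, (2E,6Z)-8-hydroxy-6-methyl-2-[(2R)-5-(4-methylpent-3-en-1-yl)-6-oxo-3,6-dihydro-2H-pyran-2-yl]octa-2,6-dien-1-yl acetate
Conditions: HF·pyridine, pyridine/THF, 0 °C → rt
Reagents that add atoms: none
Why: Fluoride-driven Si–O cleavage in a pyridine-buffered medium. The medium is neither basic enough for acetate migration or lactone opening nor acidic enough to ionise the allylic C1, C8 or C19 oxygens.

## Compound list

1 | nerol | CC(C)=CCC/C(C)=C\CO | starting material
2 | neryl tert-butyldiphenylsilyl ether | CC(C)=CCC/C(C)=C\CO[Si](c1ccccc1)(c1ccccc1)C(C)(C)C | intermediate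
3 | terminal epoxide of 2 (racemic) | CC1(C)OC1CC/C(C)=C\CO[Si](c1ccccc1)(c1ccccc1)C(C)(C)C | intermediate
4 | (6Z)-8-[(tert-butyldiphenylsilyl)oxy]-2,6-dimethyloct-6-ene-2,3-diol (racemic) | CC(C)(O)C(O)CC/C(C)=C\CO[Si](c1ccccc1)(c1ccccc1)C(C)(C)C | intermediate
5 | (4Z)-6-[(tert-butyldiphenylsilyl)oxy]-4-methylhex-4-enal | O=CCC/C(C)=C\CO[Si](c1ccccc1)(c1ccccc1)C(C)(C)C | intermediate
6 | (1,3-dioxolan-2-ylmethyl)triphenylphosphonium bromide | [Br-].c1ccc(cc1)[P+](CC1OCCO1)(c1ccccc1)c1ccccc1 | starting material
7 | bromomethyl acetate | CC(=O)OCBr | starting material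
8 | (1,3-dioxolan-2-ylmethylidene)triphenylphosphorane | C(=P(c1ccccc1)(c1ccccc1)c1ccccc1)C1OCCO1 | intermediate
9 | lithium bromide complex of the betaine from 8 and 5 (diastereomer mixture) | [Li+].[Br-].[O-]C(CC/C(C)=C\CO[Si](c1ccccc1)(c1ccccc1)C(C)(C)C)C(C1OCCO1)[P+](c1ccccc1)(c1ccccc1)c1ccccc1 | intermediate
10 | β-lithiooxy phosphonium ylide | [Li+].[O-]C(CC/C(C)=C\CO[Si](c1ccccc1)(c1ccccc1)C(C)(C)C)C(C1OCCO1)=P(c1ccccc1)(c1ccccc1)c1ccccc1 | intermediate
11 | C7-acetoxymethylated betaine (racemic; with P and O syn-periplanar, C5 and C19 are eclipsed) | [Li+].[Br-].[O-][C@@H](CC/C(C)=C\CO[Si](c1ccccc1)(c1ccccc1)C(C)(C)C)[C@](COC(C)=O)(C1OCCO1)[P+](c1ccccc1)(c1ccccc1)c1ccccc1 | intermediate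
12 | (2E,6Z)-8-[(tert-butyldiphenylsilyl)oxy]-2-(1,3-dioxolan-2-yl)-6-methylocta-2,6-dien-1-yl acetate | CC(=O)OC/C(=C\CC/C(C)=C\CO[Si](c1ccccc1)(c1ccccc1)C(C)(C)C)C1OCCO1 | intermediate
13 | (2E,6Z)-8-[(tert-butyldiphenylsilyl)oxy]-2-formyl-6-methylocta-2,6-dien-1-yl acetate | CC(=O)OC/C(=C\CC/C(C)=C\CO[Si](c1ccccc1)(c1ccccc1)C(C)(C)C)C=O | intermediate
14 | allyltributylstannane | C=CC[Sn](CCCC)(CCCC)CCCC | starting material
15 | O8-tributylstannyl ether of 16 | CC(=O)OC/C(=C\CC/C(C)=C\CO[Si](c1ccccc1)(c1ccccc1)C(C)(C)C)[C@H](O[Sn](CCCC)(CCCC)CCCC)CC=C | intermediate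
16 | (2E,6Z)-8-[(tert-butyldiphenylsilyl)oxy]-2-[(1R)-1-hydroxybut-3-en-1-yl]-6-methylocta-2,6-dien-1-yl acetate | CC(=O)OC/C(=C\CC/C(C)=C\CO[Si](c1ccccc1)(c1ccccc1)C(C)(C)C)[C@H](O)CC=C | intermediate
17 | triethyl phosphonoacetate | CCOC(=O)CP(=O)(OCC)OCC | starting material
18 | 5-bromo-2-methylpent-2-ene | CC(C)=CCCBr | starting material
19 | sodium salt of 17 | [Na+].CCOC(=O)[CH-]P(=O)(OCC)OCC | intermediate
20 | ethyl 2-(diethoxyphosphoryl)-6-methylhept-5-enoate (racemic) | CCOC(=O)C(CCC=C(C)C)P(=O)(OCC)OCC | intermediate
21 | ethyl 6-methyl-2-methylidenehept-5-enoate | CCOC(=O)C(=C)CCC=C(C)C | intermediate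
22 | lithium 6-methyl-2-methylidenehept-5-enoate | [Li+].[O-]C(=O)C(=C)CCC=C(C)C | intermediate
23 | 6-methyl-2-methylidenehept-5-enoic acid | OC(=O)C(=C)CCC=C(C)C | intermediate
24 | O-acylisourea from 23 and DCC | C=C(CCC=C(C)C)C(=O)OC(=NC1CCCCC1)NC1CCCCC1 | intermediate
25 | 6-methyl-2-methylidenehept-5-enoate of 16 (R at C8) | CC(=O)OC/C(=C\CC/C(C)=C\CO[Si](c1ccccc1)(c1ccccc1)C(C)(C)C)[C@H](OC(=O)C(=C)CCC=C(C)C)CC=C | intermediate
26 | C1 tert-butyldiphenylsilyl ether of the target | CC(=O)OC/C(=C\CC/C(C)=C\CO[Si](c1ccccc1)(c1ccccc1)C(C)(C)C)[C@H]1CC=C(CCC=C(C)C)C(=O)O1 | intermediate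
27 | (2E,6Z)-8-hydroxy-6-methyl-2-[(2R)-5-(4-methylpent-3-en-1-yl)-6-oxo-3,6-dihydro-2H-pyran-2-yl]octa-2,6-dien-1-yl acetate | CC(=O)OC/C(=C\CC/C(C)=C\CO)[C@H]1CC=C(CCC=C(C)C)C(=O)O1 | target

## Count and risks

Total steps: 12. Longest linear sequence: 9 (steps 1–6 and 10–12, from nerol). Steps 7–9 run in parallel.

**Step 4 (key step, proposed new method).**

- **What may go wrong.**
  - The first adduct may collapse to the simple disubstituted alkene before the second deprotonation.
  - The ylide or the lithium alkoxide may attack the acetate carbonyl, or acetyl may be transferred within the alkylated betaine before phosphine oxide is lost.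
  - The dioxolane may open by β-elimination at the carbanionic stage.
  - All three arise because the acetal-bearing ylide has not been taken through this sequence before.
- **Fallback (known chemistry, from 5 back to 13).**
  - 2-(1-Bromovinyl)-1,3-dioxolane is lithiated with t-BuLi at −78 °C and added to 5, which gives the allylic alcohol F1.
  - Acetylation (Ac2O, pyridine) gives the secondary acetate F2.
  - Mild aqueous acid releases the α-methylene-β-acetoxy aldehyde F3.
  - Catalytic DABCO moves the acetate from C6 to C19 by the SN2′–SN2′ sequence typical of Morita–Baylis–Hillman acetates. Under thermodynamic control this gives the E-enal 13.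

**Step 6.**

- **What may go wrong.** Turnover may be slow and facial selectivity may erode. The α-branch hinders the aldehyde, and the acetate carbonyl can compete for titanium.
- **Fallback (from 13 back to 16).** The stereocentre is set by reduction instead of C–C bond formation.
  - Indium-mediated Barbier allylation in aqueous THF gives the racemic alcohol F4.
  - Dess–Martin oxidation gives the dienone F5.
  - Corey–Bakshi–Shibata reduction with the (S)-methyl oxazaborolidine and catecholborane at −78 °C gives 16. The branched alkenyl group acts as the large substituent.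

**Step 11.**

- **What may go wrong.** Closure onto the hindered, electron-poor 1,1-disubstituted alkene may be sluggish. That leaves time for intermolecular metathesis and for exchange at the isopropylidene terminus.
- **Fallback (from 16 back to 26).** The ring is closed first and the side chain attached afterwards.
  - Acryloyl chloride gives the acrylate F6.
  - The easier metathesis to a disubstituted alkene gives the unsubstituted lactone F7.
  - Iodine and pyridine give the α-iodolactone F8.
  - Negishi coupling with the homoprenylzinc bromide F9 (from 18 and zinc) at room temperature gives 26. Oxidative addition into C–I outruns ionisation of the allylic esters.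

**Step 2.**

- **What may go wrong.** Site selectivity may be incomplete, because both alkenes are trisubstituted and differ only through the inductive and steric effect of the silyloxy group.
- **Fallback (from 2 back to 3).** N-Bromosuccinimide in aqueous THF gives the bromohydrin F10; in a polar medium the exposed chain end reacts preferentially. Potassium carbonate in methanol closes F10 to 3.

## Further compounds

F1 | step 4 | (6Z)-8-[(tert-butyldiphenylsilyl)oxy]-2-(1,3-dioxolan-2-yl)-6-methylocta-1,6-dien-3-ol (racemic) | C=C(C(O)CC/C(C)=C\CO[Si](c1ccccc1)(c1ccccc1)C(C)(C)C)C1OCCO1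
F2 | step 4 | acetate of F1 (racemic) | C=C(C(CC/C(C)=C\CO[Si](c1ccccc1)(c1ccccc1)C(C)(C)C)OC(C)=O)C1OCCO1
F3 | step 4 | (6Z)-8-[(tert-butyldiphenylsilyl)oxy]-2-formyl-6-methylocta-1,6-dien-3-yl acetate (racemic) | C=C(C=O)C(CC/C(C)=C\CO[Si](c1ccccc1)(c1ccccc1)C(C)(C)C)OC(C)=O
F4 | step 6 | racemic 16 | CC(=O)OC/C(=C\CC/C(C)=C\CO[Si](c1ccccc1)(c1ccccc1)C(C)(C)C)C(O)CC=C
F5 | step 6 | (2E,6Z)-2-(but-3-enoyl)-8-[(tert-butyldiphenylsilyl)oxy]-6-methylocta-2,6-dien-1-yl acetate | CC(=O)OC/C(=C\CC/C(C)=C\CO[Si](c1ccccc1)(c1ccccc1)C(C)(C)C)C(=O)CC=C
F6 | step 11 | acrylate of 16 | CC(=O)OC/C(=C\CC/C(C)=C\CO[Si](c1ccccc1)(c1ccccc1)C(C)(C)C)[C@H](OC(=O)C=C)CC=C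
F7 | step 11 | analogue of 26 without the C11 side chain | CC(=O)OC/C(=C\CC/C(C)=C\CO[Si](c1ccccc1)(c1ccccc1)C(C)(C)C)[C@H]1CC=CC(=O)O1
F8 | step 11 | C11-iodo derivative of F7 | CC(=O)OC/C(=C\CC/C(C)=C\CO[Si](c1ccccc1)(c1ccccc1)C(C)(C)C)[C@H]1CC=C(I)C(=O)O1
F9 | step 11 | (4-methylpent-3-en-1-yl)zinc bromide | CC(C)=CCC[Zn]Br
F10 | step 2 | (6Z)-3-bromo-8-[(tert-butyldiphenylsilyl)oxy]-2,6-dimethyloct-6-en-2-ol (racemic) | CC(C)(O)C(Br)CC/C(C)=C\CO[Si](c1ccccc1)(c1ccccc1)C(C)(C)C
A1 | alternative 1 | ethyl 3-[(tert-butyldimethylsilyl)oxy]-2-(diethoxyphosphoryl)propanoate | CCOC(=O)C(CO[Si](C)(C)C(C)(C)C)P(=O)(OCC)OCC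
A2 | alternative 1 | ethyl (2E,6Z)-2-{[(tert-butyldimethylsilyl)oxy]methyl}-8-[(tert-butyldiphenylsilyl)oxy]-6-methylocta-2,6-dienoate | CC(C)(C)[Si](C)(C)OC/C(=C\CC/C(C)=C\CO[Si](c1ccccc1)(c1ccccc1)C(C)(C)C)C(=O)OCC
A3 | alternative 1 | (2E,6Z)-2-{[(tert-butyldimethylsilyl)oxy]methyl}-8-[(tert-butyldiphenylsilyl)oxy]-6-methylocta-2,6-dienal | CC(C)(C)[Si](C)(C)OC/C(=C\CC/C(C)=C\CO[Si](c1ccccc1)(c1ccccc1)C(C)(C)C)C=O
A4 | alternative 2 | tert-butyl{[(2Z)-3-methylhept-2-en-6-yn-1-yl]oxy}diphenylsilane | C#CCC/C(C)=C\CO[Si](c1ccccc1)(c1ccccc1)C(C)(C)C
A5 | alternative 2 | (4R,10Z)-12-[(tert-butyldiphenylsilyl)oxy]-10-methyldodeca-1,10-dien-5-yn-4-ol | CC(C)(C)[Si](c1ccccc1)(c1ccccc1)OC/C=C(C)\CCC#C[C@H](O)CC=C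
A6 | alternative 2 | (4R,5Z,10Z)-12-[(tert-butyldiphenylsilyl)oxy]-10-methyl-5-(tributylstannyl)dodeca-1,5,10-trien-4-ol | CCCC[Sn](CCCC)(CCCC)/C(=C\CC/C(C)=C\CO[Si](c1ccccc1)(c1ccccc1)C(C)(C)C)[C@H](O)CC=C
A7 | alternative 3 | (6R)-6-(1-bromoethenyl)-3-(4-methylpent-3-en-1-yl)-5,6-dihydro-2H-pyran-2-one | C=C(Br)[C@H]1CC=C(CCC=C(C)C)C(=O)O1
A8 | alternative 3 | (6R)-6-{(6Z)-8-[(tert-butyldiphenylsilyl)oxy]-3-hydroxy-6-methylocta-1,6-dien-2-yl}-3-(4-methylpent-3-en-1-yl)-5,6-dihydro-2H-pyran-2-one (epimers at the carbinol) | C=C(C(O)CC/C(C)=C\CO[Si](c1ccccc1)(c1ccccc1)C(C)(C)C)[C@H]1CC=C(CCC=C(C)C)C(=O)O1
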